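**Plan**

- Numbering: tetralin C1 (side chain), C2, C3, C4 (methyl), C4a, C5 (OH), C8 (CO2H), C8a; chain C11–C16. C2 and C3 of ring B are adjacent, unfunctionalised CH2 groups between the benzylic stereocentres C1 and C4, which sit on the neighbouring arene carbons C8a and C4a, so ring B can be closed last at C2–C3 from two propenyl arms.
- Retrosynthetic cuts, in order: C16 O–acyl ester; C8 carboxyl (back to CHO, then Br); C2–C3 (ring-closing metathesis, then saturation); C1–C11 (Ireland–Claisen, the migrating carboxyl carbon becoming the C11 methyl); C4a–C4 (aromatic Claisen); C13–C14 (copper-catalysed alkyl coupling).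
- Forward: ring A is bought as 2-bromo-5-hydroxybenzaldehyde; the C4 arm goes on first, then the C1 arm together with the complete C11–C16 chain; ring B is then closed and reduced; the C8 carboxyl and the C16 ester come last.
- Stereochemistry: C4 from (R)-pentenol (Sharpless kinetic resolution) by Mitsunobu inversion and 1,3-chirality transfer in the aromatic Claisen; C1 and C11 from a CBS-derived (R)-allylic alcohol through the chair Ireland–Claisen of an E(O)-enolate; C15 from (S)-3-bromo-2-methylpropan-1-ol.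
- Protecting groups: phenol as triisopropylsilyl ether, C16–OH as tert-butyldimethylsilyl ether, C8 carried as Br and then CHO, so that once the β,γ-unsaturated ester is in place only a Pinnick oxidation and a buffered fluoride step remain.

Key step: step 15

**Route**

Step 1
Reactants: 1 (±)-(E)-pent-3-en-2-ol
Product: 2 (2R,3E)-pent-3-en-2-ol
Conditions: Ti(OiPr)4 (cat.), L-(+)-diisopropyl tartrate, t-BuOOH (0.6 equiv), 4 Å MS, CH2Cl2, −20 °C, stopped just past half conversion
Reagents that add atoms: none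
Why: Sharpless kinetic resolution, in which the L-(+)-tartrate catalyst should epoxidise the (S)-alcohol much faster, so the unreacted alcohol should be recovered as the (R)-enantiomer and separated from the polar epoxy alcohol by distillation.

Step 2
Reactants: 2 (2R,3E)-pent-3-en-2-ol; 3 2-bromo-5-hydroxybenzaldehyde
Product: 4 2-bromo-5-{[(2S,3E)-pent-3-en-2-yl]oxy}benzaldehyde
Conditions: PPh3, DIAD, THF, 0 °C → rt
Reagents that add atoms: none
Why: Mitsunobu etherification, in which the phenoxide displaces the oxyphosphonium group with inversion to give the (S)-ether, and because the allyl unit carries a methyl group at both ends an allylic transposition cannot change the constitution.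

Step 3
Reactants: 4 2-bromo-5-{[(2S,3E)-pent-3-en-2-yl]oxy}benzaldehyde
Product: 6 6-bromo-3-hydroxy-2-[(2R,3E)-pent-3-en-2-yl]benzaldehyde, via cyclohexadienone 5 (not isolated)
Conditions: Eu(fod)3 (10 mol %), toluene, 80 °C
Reagents that add atoms: none
Why: Aromatic Claisen rearrangement ([3,3] shift, then tautomerisation of the dienone), in which a meta-acyl group is known to steer the allyl unit to the flanked ortho carbon (here C4a) and the chair transition state with the ether methyl equatorial should relay the (S)-C–O centre into the (R)-benzylic centre C4 carrying an E-propenyl group.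

Step 4
Reactants: 6 6-bromo-3-hydroxy-2-[(2R,3E)-pent-3-en-2-yl]benzaldehyde
Product: 7 6-bromo-2-[(2R,3E)-pent-3-en-2-yl]-3-[(triisopropylsilyl)oxy]benzaldehyde
Conditions: TIPSCl, imidazole, DMAP (cat.), DMF, 40 °C
Reagents that add atoms: chlorotri(propan-2-yl)silane, CC(C)[Si](Cl)(C(C)C)C(C)C
Why: Silylation of the phenol gives a bulky aryl silyl ether that should survive the bases, hydrides, organolithium and aqueous acid used later and leave at the end with fluoride.

Step 5
Reactants: 7 6-bromo-2-[(2R,3E)-pent-3-en-2-yl]-3-[(triisopropylsilyl)oxy]benzaldehyde; 8 dimethyl (2-oxopropyl)phosphonate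
Product: 9 (3E)-4-{6-bromo-2-[(2R,3E)-pent-3-en-2-yl]-3-[(triisopropylsilyl)oxy]phenyl}but-3-en-2-one
Conditions: NaH, THF, 0 °C → rt
Reagents that add atoms: none
Why: Horner–Wadsworth–Emmons olefination, whose small stabilised anion should add to the doubly ortho-substituted aldehyde, is too weak a base to touch the benzylic allylic C4–H, and should give the E-enone.

Step 6
Reactants: 9 (3E)-4-{6-bromo-2-[(2R,3E)-pent-3-en-2-yl]-3-[(triisopropylsilyl)oxy]phenyl}but-3-en-2-one
Product: 10 (2R,3E)-4-{6-bromo-2-[(2R,3E)-pent-3-en-2-yl]-3-[(triisopropylsilyl)oxy]phenyl}but-3-en-2-ol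
Conditions: (S)-2-methyl-CBS-oxazaborolidine (20 mol %), catecholborane, toluene, −78 °C
Reagents that add atoms: none
Why: Corey–Bakshi–Shibata reduction, in which the alkenyl group acts as the large substituent so that the (S)-catalyst should deliver hydride to give the (R)-allylic alcohol, while catecholborane at −78 °C leaves the isolated propenyl group and the aryl bromide alone.

Step 7
Reactants: 11 (2S)-3-bromo-2-methylpropan-1-ol
Product: 12 [(2S)-3-bromo-2-methylpropoxy](tert-butyl)dimethylsilane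
Conditions: TBSCl, imidazole, CH2Cl2, 0 °C → rt
Reagents that add atoms: tert-butylchlorodimethylsilane, CC(C)(C)[Si](C)(C)Cl
Why: Standard silylation of a primary alcohol, which does not involve the stereocentre that becomes C15.

Step 8
Reactants: 12 [(2S)-3-bromo-2-methylpropoxy](tert-butyl)dimethylsilane; 13 ethyl 4-bromobutanoate
Product: 15 ethyl (6R)-7-[(tert-butyldimethylsilyl)oxy]-6-methylheptanoate, via Grignard reagent 14 (not isolated)
Conditions: Mg, THF, 50 °C; then 13, Li2CuCl4 (3 mol %), NMP, THF, 0 °C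
Reagents that add atoms: none
Why: Copper-catalysed alkyl–alkyl cross-coupling of a primary Grignard reagent with a primary alkyl bromide, which at 0 °C with NMP should outrun addition to the ester and forms C13–C14 without touching the stereocentre.

Step 9
Reactants: 15 ethyl (6R)-7-[(tert-butyldimethylsilyl)oxy]-6-methylheptanoate
Product: 16 (6R)-7-[(tert-butyldimethylsilyl)oxy]-6-methylheptanoic acid
Conditions: LiOH, THF/MeOH/H2O, rt; then cold 1 M HCl to pH 4
Reagents that add atoms: lithium hydroxide, [Li+].[OH-]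
Why: Ester saponification, which the primary silyl ether should tolerate together with the brief cold acidification.

Step 10
Reactants: 10 (2R,3E)-4-{6-bromo-2-[(2R,3E)-pent-3-en-2-yl]-3-[(triisopropylsilyl)oxy]phenyl}but-3-en-2-ol; 16 (6R)-7-[(tert-butyldimethylsilyl)oxy]-6-methylheptanoic acid
Product: 17 (2R,3E)-4-{6-bromo-2-[(2R,3E)-pent-3-en-2-yl]-3-[(triisopropylsilyl)oxy]phenyl}but-3-en-2-yl (6R)-7-[(tert-butyldimethylsilyl)oxy]-6-methylheptanoate
Conditions: DCC, DMAP (cat.), CH2Cl2, 0 °C → rt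
Reagents that add atoms: none
Why: Steglich esterification joins the two fragments under neutral conditions without touching any stereocentre.

Step 11
Reactants: 17 (2R,3E)-4-{6-bromo-2-[(2R,3E)-pent-3-en-2-yl]-3-[(triisopropylsilyl)oxy]phenyl}but-3-en-2-yl (6R)-7-[(tert-butyldimethylsilyl)oxy]-6-methylheptanoate
Product: 21 (2S,6R)-2-[(1S,2E)-1-{6-bromo-2-[(2R,3E)-pent-3-en-2-yl]-3-[(triisopropylsilyl)oxy]phenyl}but-2-en-1-yl]-7-[(tert-butyldimethylsilyl)oxy]-6-methylheptanoic acid, via lithium enolate 18 (not isolated), via silyl ketene acetal 19 (not isolated), via trimethylsilyl ester 20 (not isolated)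
Conditions: LiN(iPr)2 (1.2 equiv), THF, −78 °C; Me3SiCl/Et3N, −78 → 60 °C; then MeOH/H2O
Reagents that add atoms: none
Why: Ireland–Claisen rearrangement, in which kinetic enolisation in THF without polar additive should give the E(O)-enolate (chain cis to the allylic oxygen) and the chair transition state with the carbinol methyl equatorial should transfer the (R)-C–O centre to C1 and fix C11, the carboxyl group ending where the C11 methyl is needed and the new propenyl group forming E.

Step 12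
Reactants: 21 (2S,6R)-2-[(1S,2E)-1-{6-bromo-2-[(2R,3E)-pent-3-en-2-yl]-3-[(triisopropylsilyl)oxy]phenyl}but-2-en-1-yl]-7-[(tert-butyldimethylsilyl)oxy]-6-methylheptanoic acid
Product: 22 (2S,6R)-2-[(1S,2E)-1-{6-bromo-2-[(2R,3E)-pent-3-en-2-yl]-3-[(triisopropylsilyl)oxy]phenyl}but-2-en-1-yl]-7-[(tert-butyldimethylsilyl)oxy]-6-methylheptan-1-ol
Conditions: LiAlH4, THF, 0 °C → rt; aqueous NaOH work-up
Reagents that add atoms: none
Why: Hydride reduction of the carboxylic acid to the primary alcohol, with the aryl bromide, both silyl ethers and the isolated alkenes inert to LiAlH4 at this temperature.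

Step 13
Reactants: 22 (2S,6R)-2-[(1S,2E)-1-{6-bromo-2-[(2R,3E)-pent-3-en-2-yl]-3-[(triisopropylsilyl)oxy]phenyl}but-2-en-1-yl]-7-[(tert-butyldimethylsilyl)oxy]-6-methylheptan-1-ol
Product: 23 (2S,6R)-2-[(1S,2E)-1-{6-bromo-2-[(2R,3E)-pent-3-en-2-yl]-3-[(triisopropylsilyl)oxy]phenyl}but-2-en-1-yl]-7-[(tert-butyldimethylsilyl)oxy]-6-methylheptyl 4-methylbenzenesulfonate
Conditions: TsCl, Et3N, DMAP (cat.), CH2Cl2, 0 °C → rt
Reagents that add atoms: 4-methylbenzenesulfonyl chloride, Cc1ccc(S(=O)(=O)Cl)cc1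
Why: Sulfonylation of the primary alcohol prepares the C–O bond for hydride displacement.

Step 14
Reactants: 23 (2S,6R)-2-[(1S,2E)-1-{6-bromo-2-[(2R,3E)-pent-3-en-2-yl]-3-[(triisopropylsilyl)oxy]phenyl}but-2-en-1-yl]-7-[(tert-butyldimethylsilyl)oxy]-6-methylheptyl 4-methylbenzenesulfonate
Product: 24 tert-butyl{[(2R,6S,7R,8E)-7-{6-bromo-2-[(2R,3E)-pent-3-en-2-yl]-3-[(triisopropylsilyl)oxy]phenyl}-2,6-dimethyldec-8-en-1-yl]oxy}dimethylsilane
Conditions: LiEt3BH, THF, 0 → 40 °C
Reagents that add atoms: none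
Why: SN2 displacement of a primary tosylate by the strong hydride donor LiEt3BH, reliable even at β-branched carbons, turns the former carboxyl carbon into the C11 methyl group and so completes the skeleton needed for ring closure.

Step 15
Reactants: 24 tert-butyl{[(2R,6S,7R,8E)-7-{6-bromo-2-[(2R,3E)-pent-3-en-2-yl]-3-[(triisopropylsilyl)oxy]phenyl}-2,6-dimethyldec-8-en-1-yl]oxy}dimethylsilane
Product: 25 (1R,4R)-8-bromo-1-[(2S,6R)-7-[(tert-butyldimethylsilyl)oxy]-6-methylheptan-2-yl]-4-methyl-5-[(triisopropylsilyl)oxy]-1,4-dihydronaphthalene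
Conditions: second-generation Grubbs catalyst RuCl2(=CHPh)(PCy3)(H2IMes) (5 mol %), 1,4-benzoquinone (10 mol %), CH2Cl2 (0.005 M), 40 °C
Reagents that add atoms: none
Why: Ring-closing olefin metathesis: the ruthenium alkylidene engages one E-propenyl arm, the resulting carbene adds across the second arm to a ruthenacyclobutane, and cycloreversion forms C2=C3 and releases volatile but-2-ene, which drives the closure. The closest known reaction type is the ring-closing metathesis of ortho-diallylarenes to 1,4-dihydronaphthalenes. Ring B closes as a six-membered carbocycle by joining the two alkene carbons that become C2 and C3, and the ring allows only the cis alkene. No stereocentre is created, because C1 and C4 already carry their final configurations, so the trans-1,4 relationship is fixed before the ring exists. The step needs closure to win over intermolecular metathesis, which the ortho placement of the arms on C8a and C4a and high dilution should secure, and it needs the double bond not to migrate into conjugation with ring A (which would erase C1 or C4), for which 1,4-benzoquinone as a scavenger of ruthenium hydrides and the mild temperature are used.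

Step 16
Reactants: 25 (1R,4R)-8-bromo-1-[(2S,6R)-7-[(tert-butyldimethylsilyl)oxy]-6-methylheptan-2-yl]-4-methyl-5-[(triisopropylsilyl)oxy]-1,4-dihydronaphthalene
Product: 26 (1S,4R)-8-bromo-1-[(2S,6R)-7-[(tert-butyldimethylsilyl)oxy]-6-methylheptan-2-yl]-4-methyl-5-[(triisopropylsilyl)oxy]-1,2,3,4-tetrahydronaphthalene
Conditions: TsNHNH2, NaOAc, DME/H2O, 85 °C
Reagents that add atoms: none
Why: Diimide reduction, a concerted syn transfer of two hydrogens that should saturate the cis C2=C3 bond without hydrogenolysis of the aryl bromide and without alkene migration, so C1 and C4 are untouched (the descriptor at C1 changes only because the CIP priorities change).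

Step 17
Reactants: 26 (1S,4R)-8-bromo-1-[(2S,6R)-7-[(tert-butyldimethylsilyl)oxy]-6-methylheptan-2-yl]-4-methyl-5-[(triisopropylsilyl)oxy]-1,2,3,4-tetrahydronaphthalene
Product: 28 (5R,8S)-8-[(2S,6R)-7-[(tert-butyldimethylsilyl)oxy]-6-methylheptan-2-yl]-5-methyl-4-[(triisopropylsilyl)oxy]-5,6,7,8-tetrahydronaphthalene-1-carbaldehyde, via aryllithium 27 (not isolated)
Conditions: t-BuLi (2.1 equiv), Et2O, −78 °C; DMF, −78 → 0 °C; H2O
Reagents that add atoms: N,N-dimethylformamide, CN(C)C=O
Why: Bromine–lithium exchange followed by formylation, the exchange at −78 °C being far faster than any deprotonation and the aldehyde serving as a carboxyl precursor that needs no protecting group.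

Step 18
Reactants: 28 (5R,8S)-8-[(2S,6R)-7-[(tert-butyldimethylsilyl)oxy]-6-methylheptan-2-yl]-5-methyl-4-[(triisopropylsilyl)oxy]-5,6,7,8-tetrahydronaphthalene-1-carbaldehyde
Product: 29 (5R,8S)-8-[(2S,6R)-7-hydroxy-6-methylheptan-2-yl]-5-methyl-4-[(triisopropylsilyl)oxy]-5,6,7,8-tetrahydronaphthalene-1-carbaldehyde
Conditions: AcOH/THF/H2O (3:1:1), 35 °C
Reagents that add atoms: none
Why: Acid-mediated desilylation, in which a primary alkyl tert-butyldimethylsilyl ether is cleaved by aqueous acetic acid while the aryl triisopropylsilyl ether is stable to acid.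

Step 19
Reactants: 29 (5R,8S)-8-[(2S,6R)-7-hydroxy-6-methylheptan-2-yl]-5-methyl-4-[(triisopropylsilyl)oxy]-5,6,7,8-tetrahydronaphthalene-1-carbaldehyde; 30 4-methylpent-3-enoic acid
Product: 31 (2R,6S)-6-[(1S,4R)-8-formyl-4-methyl-5-[(triisopropylsilyl)oxy]-1,2,3,4-tetrahydronaphthalen-1-yl]-2-methylheptyl 4-methylpent-3-enoate
Conditions: DCC, DMAP (cat.), CH2Cl2, 0 °C → rt
Reagents that add atoms: none
Why: Steglich esterification of the primary alcohol, where low temperature and only catalytic DMAP should keep the β,γ-double bond of the acid out of conjugation.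

Step 20
Reactants: 31 (2R,6S)-6-[(1S,4R)-8-formyl-4-methyl-5-[(triisopropylsilyl)oxy]-1,2,3,4-tetrahydronaphthalen-1-yl]-2-methylheptyl 4-methylpent-3-enoate
Product: 32 (5R,8S)-5-methyl-8-{(2S,6R)-6-methyl-7-[(4-methylpent-3-enoyl)oxy]heptan-2-yl}-4-[(triisopropylsilyl)oxy]-5,6,7,8-tetrahydronaphthalene-1-carboxylic acid
Conditions: NaClO2, NaH2PO4, 2-methylbut-2-ene (large excess), t-BuOH/THF/H2O, 0 °C → rt
Reagents that add atoms: sodium chlorite, [Na+].[O-]Cl=O
Why: Pinnick oxidation, in which chlorous acid oxidises the aldehyde to the acid at about pH 4 and the excess 2-methylbut-2-ene traps hypochlorous acid before it can reach the trisubstituted alkene or the arene.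

Step 21
Reactants: 32 (5R,8S)-5-methyl-8-{(2S,6R)-6-methyl-7-[(4-methylpent-3-enoyl)oxy]heptan-2-yl}-4-[(triisopropylsilyl)oxy]-5,6,7,8-tetrahydronaphthalene-1-carboxylic acid
Product: 33 (5R,8S)-4-hydroxy-5-methyl-8-{(2S,6R)-6-methyl-7-[(4-methylpent-3-enoyl)oxy]heptan-2-yl}-5,6,7,8-tetrahydronaphthalene-1-carboxylic acid
Conditions: TBAF, AcOH (1:1), THF, 0 °C → rt
Reagents that add atoms: none
Why: Fluoride-mediated cleavage of the aryl silyl ether, fast at 0 °C and buffered with acetic acid so that the β,γ-unsaturated ester should neither isomerise nor be cleaved.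

**Compound list**

1 | (±)-(E)-pent-3-en-2-ol | C/C=C/C(C)O | starting material
2 | (2R,3E)-pent-3-en-2-ol | C/C=C/[C@@H](C)O | intermediate
3 | 2-bromo-5-hydroxybenzaldehyde | O=Cc1cc(O)ccc1Br | starting material
4 | 2-bromo-5-{[(2S,3E)-pent-3-en-2-yl]oxy}benzaldehyde | C/C=C/[C@H](C)Oc1ccc(Br)c(C=O)c1 | intermediate
5 | (6R)-2-bromo-5-oxo-6-[(2R,3E)-pent-3-en-2-yl]cyclohexa-1,3-diene-1-carbaldehyde (Claisen dienone, not isolated) | O=C1C=CC(Br)=C(C=O)[C@H]1[C@H](C)/C=C/C | intermediate
6 | 6-bromo-3-hydroxy-2-[(2R,3E)-pent-3-en-2-yl]benzaldehyde | C/C=C/[C@@H](C)c1c(O)ccc(Br)c1C=O | intermediate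
7 | 6-bromo-2-[(2R,3E)-pent-3-en-2-yl]-3-[(triisopropylsilyl)oxy]benzaldehyde | C/C=C/[C@@H](C)c1c(O[Si](C(C)C)(C(C)C)C(C)C)ccc(Br)c1C=O | intermediate
8 | dimethyl (2-oxopropyl)phosphonate | COP(=O)(CC(C)=O)OC | starting material
9 | (3E)-4-{6-bromo-2-[(2R,3E)-pent-3-en-2-yl]-3-[(triisopropylsilyl)oxy]phenyl}but-3-en-2-one | C/C=C/[C@@H](C)c1c(O[Si](C(C)C)(C(C)C)C(C)C)ccc(Br)c1/C=C/C(C)=O | intermediate
10 | (2R,3E)-4-{6-bromo-2-[(2R,3E)-pent-3-en-2-yl]-3-[(triisopropylsilyl)oxy]phenyl}but-3-en-2-ol | C/C=C/[C@@H](C)c1c(O[Si](C(C)C)(C(C)C)C(C)C)ccc(Br)c1/C=C/[C@@H](C)O | intermediate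
11 | (2S)-3-bromo-2-methylpropan-1-ol | OC[C@H](C)CBr | starting material
12 | [(2S)-3-bromo-2-methylpropoxy](tert-butyl)dimethylsilane | CC(C)(C)[Si](C)(C)OC[C@H](C)CBr | intermediate
13 | ethyl 4-bromobutanoate | CCOC(=O)CCCBr | starting material
14 | bromo{(2S)-3-[(tert-butyldimethylsilyl)oxy]-2-methylpropyl}magnesium (Grignard reagent, not isolated) | CC(C)(C)[Si](C)(C)OC[C@H](C)C[Mg]Br | intermediate
15 | ethyl (6R)-7-[(tert-butyldimethylsilyl)oxy]-6-methylheptanoate | CC(C)(C)[Si](C)(C)OC[C@H](C)CCCCC(=O)OCC | intermediate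
16 | (6R)-7-[(tert-butyldimethylsilyl)oxy]-6-methylheptanoic acid | CC(C)(C)[Si](C)(C)OC[C@H](C)CCCCC(=O)O | intermediate
17 | (2R,3E)-4-{6-bromo-2-[(2R,3E)-pent-3-en-2-yl]-3-[(triisopropylsilyl)oxy]phenyl}but-3-en-2-yl (6R)-7-[(tert-butyldimethylsilyl)oxy]-6-methylheptanoate | CC(C)(C)[Si](C)(C)OC[C@H](C)CCCCC(=O)O[C@H](C)/C=C/c1c(Br)ccc(O[Si](C(C)C)(C(C)C)C(C)C)c1[C@H](C)/C=C/C | intermediate
18 | lithium enolate of 17, E(O) geometry with the chain cis to the allylic oxygen (not isolated) | CC(C)(C)[Si](C)(C)OC[C@H](C)CCC/C=C(/O[Li])O[C@H](C)/C=C/c1c(Br)ccc(O[Si](C(C)C)(C(C)C)C(C)C)c1[C@H](C)/C=C/C | intermediate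
19 | trimethylsilyl ketene acetal of 17, chain trans to OSiMe3 (not isolated) | CC(C)(C)[Si](C)(C)OC[C@H](C)CCC/C=C(/O[Si](C)(C)C)O[C@H](C)/C=C/c1c(Br)ccc(O[Si](C(C)C)(C(C)C)C(C)C)c1[C@H](C)/C=C/C | intermediate
20 | trimethylsilyl ester of acid 21 (not isolated) | CC(C)(C)[Si](C)(C)OC[C@H](C)CCC[C@H](C(=O)O[Si](C)(C)C)[C@H](/C=C/C)c1c(Br)ccc(O[Si](C(C)C)(C(C)C)C(C)C)c1[C@H](C)/C=C/C | intermediate
21 | (2S,6R)-2-[(1S,2E)-1-{6-bromo-2-[(2R,3E)-pent-3-en-2-yl]-3-[(triisopropylsilyl)oxy]phenyl}but-2-en-1-yl]-7-[(tert-butyldimethylsilyl)oxy]-6-methylheptanoic acid | CC(C)(C)[Si](C)(C)OC[C@H](C)CCC[C@H](C(=O)O)[C@H](/C=C/C)c1c(Br)ccc(O[Si](C(C)C)(C(C)C)C(C)C)c1[C@H](C)/C=C/C | intermediate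
22 | (2S,6R)-2-[(1S,2E)-1-{6-bromo-2-[(2R,3E)-pent-3-en-2-yl]-3-[(triisopropylsilyl)oxy]phenyl}but-2-en-1-yl]-7-[(tert-butyldimethylsilyl)oxy]-6-methylheptan-1-ol | CC(C)(C)[Si](C)(C)OC[C@H](C)CCC[C@H](CO)[C@H](/C=C/C)c1c(Br)ccc(O[Si](C(C)C)(C(C)C)C(C)C)c1[C@H](C)/C=C/C | intermediate
23 | 4-methylbenzenesulfonate of alcohol 22 | CC(C)(C)[Si](C)(C)OC[C@H](C)CCC[C@H](COS(=O)(=O)c2ccc(C)cc2)[C@H](/C=C/C)c1c(Br)ccc(O[Si](C(C)C)(C(C)C)C(C)C)c1[C@H](C)/C=C/C | intermediate
24 | tert-butyl{[(2R,6S,7R,8E)-7-{6-bromo-2-[(2R,3E)-pent-3-en-2-yl]-3-[(triisopropylsilyl)oxy]phenyl}-2,6-dimethyldec-8-en-1-yl]oxy}dimethylsilane | CC(C)(C)[Si](C)(C)OC[C@H](C)CCC[C@H](C)[C@H](/C=C/C)c1c(Br)ccc(O[Si](C(C)C)(C(C)C)C(C)C)c1[C@H](C)/C=C/C | intermediate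
25 | (1R,4R)-8-bromo-1-[(2S,6R)-7-[(tert-butyldimethylsilyl)oxy]-6-methylheptan-2-yl]-4-methyl-5-[(triisopropylsilyl)oxy]-1,4-dihydronaphthalene (trans) | CC(C)(C)[Si](C)(C)OC[C@H](C)CCC[C@H](C)[C@@H]1C=C[C@@H](C)c2c(O[Si](C(C)C)(C(C)C)C(C)C)ccc(Br)c21 | intermediate
26 | (1S,4R)-8-bromo-1-[(2S,6R)-7-[(tert-butyldimethylsilyl)oxy]-6-methylheptan-2-yl]-4-methyl-5-[(triisopropylsilyl)oxy]-1,2,3,4-tetrahydronaphthalene | CC(C)(C)[Si](C)(C)OC[C@H](C)CCC[C@H](C)[C@@H]1CC[C@@H](C)c2c(O[Si](C(C)C)(C(C)C)C(C)C)ccc(Br)c21 | intermediate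
27 | [(5R,8S)-8-[(2S,6R)-7-[(tert-butyldimethylsilyl)oxy]-6-methylheptan-2-yl]-5-methyl-4-[(triisopropylsilyl)oxy]-5,6,7,8-tetrahydronaphthalen-1-yl]lithium (not isolated) | CC(C)(C)[Si](C)(C)OC[C@H](C)CCC[C@H](C)[C@@H]1CC[C@@H](C)c2c(O[Si](C(C)C)(C(C)C)C(C)C)ccc([Li])c21 | intermediate
28 | (5R,8S)-8-[(2S,6R)-7-[(tert-butyldimethylsilyl)oxy]-6-methylheptan-2-yl]-5-methyl-4-[(triisopropylsilyl)oxy]-5,6,7,8-tetrahydronaphthalene-1-carbaldehyde | CC(C)(C)[Si](C)(C)OC[C@H](C)CCC[C@H](C)[C@@H]1CC[C@@H](C)c2c(O[Si](C(C)C)(C(C)C)C(C)C)ccc(C=O)c21 | intermediate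
29 | (5R,8S)-8-[(2S,6R)-7-hydroxy-6-methylheptan-2-yl]-5-methyl-4-[(triisopropylsilyl)oxy]-5,6,7,8-tetrahydronaphthalene-1-carbaldehyde | OC[C@H](C)CCC[C@H](C)[C@@H]1CC[C@@H](C)c2c(O[Si](C(C)C)(C(C)C)C(C)C)ccc(C=O)c21 | intermediate
30 | 4-methylpent-3-enoic acid | CC(C)=CCC(=O)O | starting material
31 | (2R,6S)-6-[(1S,4R)-8-formyl-4-methyl-5-[(triisopropylsilyl)oxy]-1,2,3,4-tetrahydronaphthalen-1-yl]-2-methylheptyl 4-methylpent-3-enoate | CC(C)=CCC(=O)OC[C@H](C)CCC[C@H](C)[C@@H]1CC[C@@H](C)c2c(O[Si](C(C)C)(C(C)C)C(C)C)ccc(C=O)c21 | intermediate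
32 | (5R,8S)-5-methyl-8-{(2S,6R)-6-methyl-7-[(4-methylpent-3-enoyl)oxy]heptan-2-yl}-4-[(triisopropylsilyl)oxy]-5,6,7,8-tetrahydronaphthalene-1-carboxylic acid | CC(C)=CCC(=O)OC[C@H](C)CCC[C@H](C)[C@@H]1CC[C@@H](C)c2c(O[Si](C(C)C)(C(C)C)C(C)C)ccc(C(=O)O)c21 | intermediate
33 | (5R,8S)-4-hydroxy-5-methyl-8-{(2S,6R)-6-methyl-7-[(4-methylpent-3-enoyl)oxy]heptan-2-yl}-5,6,7,8-tetrahydronaphthalene-1-carboxylic acid | CC(C)=CCC(=O)OC[C@H](C)CCC[C@H](C)[C@@H]1CC[C@@H](C)c2c(O)ccc(C(=O)O)c21 | target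

**Step count**

Total: 21 steps. Longest linear sequence: 18 steps (steps 1–6 and 10–21); the chain fragment (steps 7–9) joins at step 10.

**Steps most likely to fail, with fallbacks**

Step 3 (aromatic Claisen). The allyl unit may migrate to the unhindered ortho carbon (C6) instead of the flanked C4a, and forcing the rearrangement may erode the chirality transfer. The fallback sets out from 3 and 2 and returns at 6. Compound 3 would be iodinated at its open ortho position with N-iodosuccinimide to give 2-bromo-5-hydroxy-4-iodobenzaldehyde F1. Mitsunobu etherification with 2 would give 2-bromo-4-iodo-5-{[(2S,3E)-pent-3-en-2-yl]oxy}benzaldehyde F2. The Claisen rearrangement then has only the flanked ortho carbon free and should give 6-bromo-3-hydroxy-4-iodo-2-[(2R,3E)-pent-3-en-2-yl]benzaldehyde F3. The blocking iodine would be removed by chemoselective hydrodeiodination with zerovalent palladium (Pd(PPh3)4, HCO2Na, DMF), where oxidative addition into C–I is far faster than into C–Br, to give 6.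

Step 15 (ring-closing metathesis). Initiation at two allylically branched propenyl groups flanked by ortho substituents may be slow, and ruthenium hydrides may move the new double bond into conjugation and destroy C1 or C4. The fallback sets out from 24 and returns at 25 without metathesis. Ozonolysis of both propenyl groups with NaBH4 work-up should give the diol F7. Mesylation (MsCl, Et3N) should give the bis(methanesulfonate) F8. Double displacement with Na2S under dilution should give the seven-membered cyclic sulfide F9, and mCPBA should oxidise it to the sulfone F10. Ramberg–Bäcklund ring contraction (KOH on Al2O3, CBr2F2, t-BuOH) extrudes SO2 and should form C2=C3 of 25, the sulfone α-carbons being C2 and C3 so that C1 and C4 are not touched.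

Step 11 (Ireland–Claisen). Enolate geometry may be incompletely controlled, or the [3,3] shift at the crowded benzylic terminus may be slow, either of which would give C11 epimers or poor conversion. The fallback sets out from 16 and 10 and returns at 22. Acid 16 would be converted into (6R)-7-[(tert-butyldimethylsilyl)oxy]-N,N,6-trimethylheptanamide F4 (Me2NH, carbodiimide). O-Methylation (MeOTf) followed by NaOMe should give the amide acetal (6R)-7-[(tert-butyldimethylsilyl)oxy]-1,1-dimethoxy-N,N,6-trimethylheptan-1-amine F5. Heating F5 with 10 in xylene at 140 °C is an Eschenmoser–Claisen rearrangement; allylic strain with the NMe2 group places the chain cis to the allylic oxygen in the ketene N,O-acetal, the same geometry as the E(O)-enolate, so the same chair should give the amide (2S,6R)-2-[(1S,2E)-1-{6-bromo-2-[(2R,3E)-pent-3-en-2-yl]-3-[(triisopropylsilyl)oxy]phenyl}but-2-en-1-yl]-7-[(tert-butyldimethylsilyl)oxy]-N,N,6-trimethylheptanamide F6. Reduction with lithium amidotrihydroborate (LiH2NBH3) should give alcohol 22.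

**Further compounds**

F1 | step 3 | 2-bromo-5-hydroxy-4-iodobenzaldehyde | O=Cc1cc(O)c(I)cc1Br
F2 | step 3 | 2-bromo-4-iodo-5-{[(2S,3E)-pent-3-en-2-yl]oxy}benzaldehyde | C/C=C/[C@H](C)Oc1cc(C=O)c(Br)cc1I
F3 | step 3 | 6-bromo-3-hydroxy-4-iodo-2-[(2R,3E)-pent-3-en-2-yl]benzaldehyde | C/C=C/[C@@H](C)c1c(O)c(I)cc(Br)c1C=O
F4 | step 11 | (6R)-7-[(tert-butyldimethylsilyl)oxy]-N,N,6-trimethylheptanamide | CC(C)(C)[Si](C)(C)OC[C@H](C)CCCCC(=O)N(C)C
F5 | step 11 | (6R)-7-[(tert-butyldimethylsilyl)oxy]-1,1-dimethoxy-N,N,6-trimethylheptan-1-amine | CC(C)(C)[Si](C)(C)OC[C@H](C)CCCCC(OC)(OC)N(C)C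
F6 | step 11 | (2S,6R)-2-[(1S,2E)-1-{6-bromo-2-[(2R,3E)-pent-3-en-2-yl]-3-[(triisopropylsilyl)oxy]phenyl}but-2-en-1-yl]-7-[(tert-butyldimethylsilyl)oxy]-N,N,6-trimethylheptanamide | CC(C)(C)[Si](C)(C)OC[C@H](C)CCC[C@H](C(=O)N(C)C)[C@H](/C=C/C)c1c(Br)ccc(O[Si](C(C)C)(C(C)C)C(C)C)c1[C@H](C)/C=C/C
F7 | step 15 | diol: 24 with each CH=CH–CH3 arm replaced by CH2OH, configurations unchanged | CC(C)(C)[Si](C)(C)OC[C@H](C)CCC[C@H](C)[C@H](CO)c1c(Br)ccc(O[Si](C(C)C)(C(C)C)C(C)C)c1[C@H](C)CO
F8 | step 15 | bis(methanesulfonate) of diol F7 | CC(C)(C)[Si](C)(C)OC[C@H](C)CCC[C@H](C)[C@H](COS(C)(=O)=O)c1c(Br)ccc(O[Si](C(C)C)(C(C)C)C(C)C)c1[C@H](C)COS(C)(=O)=O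
F9 | step 15 | seven-membered cyclic sulfide (1,3,4,5-tetrahydro-2-benzothiepine with S between C2 and C3, substituents and configurations as in 25) | CC(C)(C)[Si](C)(C)OC[C@H](C)CCC[C@H](C)[C@@H]1CSC[C@@H](C)c2c(O[Si](C(C)C)(C(C)C)C(C)C)ccc(Br)c21
F10 | step 15 | S,S-dioxide (sulfone) of sulfide F9 | CC(C)(C)[Si](C)(C)OC[C@H](C)CCC[C@H](C)[C@@H]1CS(=O)(=O)C[C@@H](C)c2c(O[Si](C(C)C)(C(C)C)C(C)C)ccc(Br)c21
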